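**Plan**
Retrosynthesis: the N-benzyl group is removed last; the nitrogen ring is cut at N2–C1 and C1–C8a (Pictet–Spengler with acetaldehyde), then the biaryl bond C5–C1' (Suzuki–Miyaura), the C4–C4a bond (aryl Grignard plus alaninol sulfamidate) and the oxygenated naphthalene ring (annulation of an ortho-methallyl benzamide).
Forward: the naphthalene is built and borylated; the aminopropyl chain is joined to the dimethoxybenzene, which is brominated, N-benzylated and coupled with the naphthalene while still open-chain; the nitrogen ring closes last and the benzyl group is then removed.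
Enabling feature: C8a is para to the C6 methoxy and ortho to the C8 methoxy group, and C1 is peri to that C8 methoxy group and 1,3 to the C3 methyl across N2. Closure is therefore fast and reversible, and the (1S,3S)-trans isomer (pseudoaxial C1 methyl, equatorial C3 methyl) is the most stable form of the nitrogen ring.
Stereochemistry: C3 comes from L-alaninol and is never a reacting centre; C1 is set in the ring closure under thermodynamic control relative to C3.

Key step: step 13

Remark: the target SMILES fixes C1 and C3 but not the sense of the hindered C5–C1' axis, so the axis is left uncontrolled and 22, 23 and 25–28 are expected as pairs of atropisomers with the same carbon stereocentres.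

**Route**

Step 1
Reactants: 1 N,N-diethyl-2-methoxybenzamide; 2 methallyl bromide (3-bromo-2-methylprop-1-ene)
Product: 5 N,N-diethyl-2-methoxy-6-(2-methylprop-2-en-1-yl)benzamide, via aryllithium 3 (not isolated), via arylmagnesium bromide 4 (not isolated)
Conditions: s-BuLi, TMEDA, THF, −78 °C; MgBr2·OEt2, −78 → 0 °C; then 2, 0 °C → rt
Reagents that add atoms: none
Why: Directed ortho-metalation, in which the diethylamide as the stronger director guides s-BuLi/TMEDA to C6, followed by transmetalation to magnesium so that the aryl nucleophile is allylated cleanly by the methallyl bromide.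

Step 2
Reactants: 5 N,N-diethyl-2-methoxy-6-(2-methylprop-2-en-1-yl)benzamide
Product: 7 8-methoxy-3-methylnaphthalen-1-ol, via lithiated amide 6 (not isolated)
Conditions: LiN(iPr)2 (LDA, 2.2 equiv), THF, −78 °C → rt; then 1 M HCl
Reagents that add atoms: none
Why: Anionic ring annulation of an ortho-allylbenzamide, in which the benzylic-allylic anion closes a six-membered ring on the amide carbonyl through its terminal carbon, diethylamide is expelled and the ketone tautomerises to the naphthol.

Step 3
Reactants: 7 8-methoxy-3-methylnaphthalen-1-ol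
Product: 8 1,8-dimethoxy-3-methylnaphthalene
Conditions: NaH, MeI, DMF, 0 °C → rt
Reagents that add atoms: iodomethane, CI
Why: Williamson etherification, with NaH used because the peri hydrogen-bonded naphthol needs full deprotonation before O-alkylation.

Step 4
Reactants: 8 1,8-dimethoxy-3-methylnaphthalene
Product: 9 1-bromo-4,5-dimethoxy-2-methylnaphthalene
Conditions: NBS (1.0 equiv), MeCN, 0 °C → rt, dark
Reagents that add atoms: N-bromosuccinimide, O=C1CCC(=O)N1Br
Why: Electrophilic aromatic bromination, expected at C4 of 8 because that carbon is para to a methoxy group and further activated by the ortho methyl group, unlike C5 in the other ring.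

Step 5
Reactants: 9 1-bromo-4,5-dimethoxy-2-methylnaphthalene
Product: 12 (4,5-dimethoxy-2-methylnaphthalen-1-yl)boronic acid, via aryllithium 10 (not isolated), via lithium triisopropoxyborate 11 (not isolated)
Conditions: n-BuLi, THF, −78 °C; B(OiPr)3, −78 °C → rt; then 1 M HCl
Reagents that add atoms: triisopropyl borate, CC(C)OB(OC(C)C)OC(C)C; water, O
Why: Bromine–lithium exchange, borylation of the aryllithium and hydrolysis of the borate is the standard route to hindered arylboronic acids.

Step 6
Reactants: 13 tert-butyl N-[(2S)-1-hydroxypropan-2-yl]carbamate (N-Boc-L-alaninol)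
Product: 14 tert-butyl (4S)-4-methyl-1,2,3-oxathiazolidine-3-carboxylate 2-oxide (both sulfur epimers)
Conditions: SOCl2, pyridine, MeCN, −40 °C → rt
Reagents that add atoms: thionyl chloride, O=S(Cl)Cl
Why: Cyclisation of an N-Boc 1,2-amino alcohol with thionyl chloride gives the cyclic sulfamidite through O–S and N–S bond formation only, so the carbon stereocentre is not touched.

Step 7
Reactants: 14 tert-butyl (4S)-4-methyl-1,2,3-oxathiazolidine-3-carboxylate 2-oxide
Product: 15 tert-butyl (4S)-4-methyl-1,2,3-oxathiazolidine-3-carboxylate 2,2-dioxide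
Conditions: RuCl3·xH2O (1 mol %), NaIO4, MeCN/H2O, 0 °C
Reagents that add atoms: sodium periodate, [Na+].[O-]I(=O)(=O)=O
Why: RuO4 generated catalytically from RuCl3 and NaIO4 oxidises the sulfamidite sulfur to the sulfamidate, the usual second stage of cyclic sulfamidate synthesis.

Step 8
Reactants: 15 tert-butyl (4S)-4-methyl-1,2,3-oxathiazolidine-3-carboxylate 2,2-dioxide; 16 1-bromo-3,5-dimethoxybenzene
Product: 19 tert-butyl N-[(2S)-1-(3,5-dimethoxyphenyl)propan-2-yl]carbamate, via Grignard reagent 17 (not isolated), via N-sulfamate salt 18 (not isolated)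
Conditions: 16, Mg turnings, THF, reflux; then CuBr·SMe2 (10 mol %), 15, THF, −20 °C → rt; then 10% aq. citric acid, rt
Reagents that add atoms: none
Why: Copper-catalysed SN2 opening of the cyclic sulfamidate by the aryl Grignard reagent takes place at the primary C–O carbon, so the (S) centre is carried over unchanged, and mild aqueous acid then hydrolyses the N-sulfamate while the Boc group stays.

Step 9
Reactants: 19 tert-butyl N-[(2S)-1-(3,5-dimethoxyphenyl)propan-2-yl]carbamate
Product: 20 tert-butyl N-[(2S)-1-(2-bromo-3,5-dimethoxyphenyl)propan-2-yl]carbamate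
Conditions: NBS (1.0 equiv), MeCN, 0 °C
Reagents that add atoms: N-bromosuccinimide, O=C1CCC(=O)N1Br
Why: Electrophilic bromination of the 3,5-dimethoxyalkylbenzene is expected at C2, ortho to the side chain and para to a methoxy group, and not at the more crowded C4 between the two methoxy groups.

Step 10
Reactants: 20 tert-butyl N-[(2S)-1-(2-bromo-3,5-dimethoxyphenyl)propan-2-yl]carbamate
Product: 21 tert-butyl N-benzyl-N-[(2S)-1-(2-bromo-3,5-dimethoxyphenyl)propan-2-yl]carbamate
Conditions: NaH, BnBr, DMF, 0 °C → rt
Reagents that add atoms: benzyl bromide, BrCc1ccccc1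
Why: N-Alkylation of the carbamate anion installs the benzyl group needed for the ring closure and removes the N–H that could otherwise undergo palladium-catalysed intramolecular N-arylation to an indoline during the coupling.

Step 11
Reactants: 21 tert-butyl N-benzyl-N-[(2S)-1-(2-bromo-3,5-dimethoxyphenyl)propan-2-yl]carbamate; 12 (4,5-dimethoxy-2-methylnaphthalen-1-yl)boronic acid
Product: 22 tert-butyl N-benzyl-N-[(2S)-1-[2-(4,5-dimethoxy-2-methylnaphthalen-1-yl)-3,5-dimethoxyphenyl]propan-2-yl]carbamate
Conditions: 12 (1.5 equiv), Pd(OAc)2 (5 mol %), SPhos (10 mol %), K3PO4, toluene/H2O (10:1), 100 °C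
Reagents that add atoms: none
Why: Suzuki–Miyaura coupling with the bulky, electron-rich biarylphosphine SPhos is established for tetra-ortho-substituted biaryls, the ligand speeding oxidative addition to the electron-rich bromide and reductive elimination at the crowded junction.

Step 12
Reactants: 22 tert-butyl N-benzyl-N-[(2S)-1-[2-(4,5-dimethoxy-2-methylnaphthalen-1-yl)-3,5-dimethoxyphenyl]propan-2-yl]carbamate
Product: 23 (2S)-N-benzyl-1-[2-(4,5-dimethoxy-2-methylnaphthalen-1-yl)-3,5-dimethoxyphenyl]propan-2-amine
Conditions: 4 M HCl in 1,4-dioxane, rt; then aq. NaOH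
Reagents that add atoms: none
Why: Acidolysis of the tert-butyl carbamate, run with HCl in dioxane so that the tert-butyl cation leaves as isobutene and does not alkylate the electron-rich rings as it could in neat TFA.

Step 13
Reactants: 23 (2S)-N-benzyl-1-[2-(4,5-dimethoxy-2-methylnaphthalen-1-yl)-3,5-dimethoxyphenyl]propan-2-amine; 24 acetaldehyde
Product: 27 (1S,3S)-2-benzyl-5-(4,5-dimethoxy-2-methylnaphthalen-1-yl)-6,8-dimethoxy-1,3-dimethyl-1,2,3,4-tetrahydroisoquinoline, via iminium trifluoroacetate 25 (not isolated), via (1R,3S)-cis epimer 26 (not isolated)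
Conditions: 24 (3 equiv), TFA (2 equiv), 4 Å MS, CH2Cl2, 0 °C → rt, sealed; then evaporation, TFA/CH2Cl2 (1:4), 40 °C until the epimer composition is constant; aq. NaHCO3
Reagents that add atoms: none
Why: Condensation of the secondary amine with acetaldehyde in TFA gives the N-benzyl-N-ethylidene iminium ion 25, which the aryl carbon that becomes C8a attacks in an intramolecular Mannich-type electrophilic substitution, the Pictet–Spengler reaction, well known for N-benzyl arylisopropylamines. The nitrogen ring closes in a 6-endo-trig mode, and N2–C1 and C1–C8a form in the same operation. C8a is the only free carbon ortho to the side chain, since the naphthyl group occupies the other one, and it is para to the C6 methoxy and ortho to the C8 methoxy group, which secures both regiochemistry and rate. The new centre C1 is controlled by the fixed (S) centre C3 through product stability: the C8 methoxy group and the N-benzyl group force the C1 methyl pseudoaxial, and only the (1S,3S)-trans isomer 27 combines this with an equatorial C3 methyl. Any (1R,3S)-cis epimer 26 formed under kinetic control should ionise in acid at the C1–N bond, the benzylic cation being stabilised by the same two methoxy groups, or revert to 25, and reclose to 27, as in acid epimerisations of electron-rich tetrahydroisoquinolines and tetrahydro-beta-carbolines. The selectivity required is therefore trans over cis at C1, and the second, aldehyde-free acid stage is there to reach it by equilibration.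

Step 14
Reactants: 27 (1S,3S)-2-benzyl-5-(4,5-dimethoxy-2-methylnaphthalen-1-yl)-6,8-dimethoxy-1,3-dimethyl-1,2,3,4-tetrahydroisoquinoline
Product: 28 (1S,3S)-5-(4,5-dimethoxy-2-methylnaphthalen-1-yl)-6,8-dimethoxy-1,3-dimethyl-1,2,3,4-tetrahydroisoquinoline
Conditions: H2 (1 atm), 10% Pd/C, MeOH, rt
Reagents that add atoms: none
Why: Hydrogenolysis over Pd/C cleaves the exocyclic N-benzyl bond in preference to the endocyclic, fully substituted benzylic C1–N bond, which the ring holds out of alignment with the arene, so C1 and C3 are untouched.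

**Compound list**

1 | N,N-diethyl-2-methoxybenzamide | CCN(CC)C(=O)c1ccccc1OC | starting material
2 | methallyl bromide (3-bromo-2-methylprop-1-ene) | CC(=C)CBr | starting material
3 | [2-(diethylcarbamoyl)-3-methoxyphenyl]lithium | CCN(CC)C(=O)c1c([Li])cccc1OC | intermediate
4 | [2-(diethylcarbamoyl)-3-methoxyphenyl]magnesium bromide | CCN(CC)C(=O)c1c([Mg]Br)cccc1OC | intermediate
5 | N,N-diethyl-2-methoxy-6-(2-methylprop-2-en-1-yl)benzamide | CCN(CC)C(=O)c1c(CC(C)=C)cccc1OC | intermediate
6 | N,N-diethyl-2-(1-lithio-2-methylprop-2-en-1-yl)-6-methoxybenzamide | CCN(CC)C(=O)c1c(C([Li])C(C)=C)cccc1OC | intermediate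
7 | 8-methoxy-3-methylnaphthalen-1-ol | Cc1cc(O)c2c(OC)cccc2c1 | intermediate
8 | 1,8-dimethoxy-3-methylnaphthalene | Cc1cc(OC)c2c(OC)cccc2c1 | intermediate
9 | 1-bromo-4,5-dimethoxy-2-methylnaphthalene | Cc1cc(OC)c2c(OC)cccc2c1Br | intermediate
10 | (4,5-dimethoxy-2-methylnaphthalen-1-yl)lithium | [Li]c1c(C)cc(OC)c2c(OC)cccc12 | intermediate
11 | lithium (4,5-dimethoxy-2-methylnaphthalen-1-yl)tri(propan-2-yloxy)borate | [Li+].CC(C)O[B-](OC(C)C)(OC(C)C)c1c(C)cc(OC)c2c(OC)cccc12 | intermediate
12 | (4,5-dimethoxy-2-methylnaphthalen-1-yl)boronic acid | Cc1cc(OC)c2c(OC)cccc2c1B(O)O | intermediate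
13 | tert-butyl N-[(2S)-1-hydroxypropan-2-yl]carbamate (N-Boc-L-alaninol) | C[C@H](NC(=O)OC(C)(C)C)CO | starting material
14 | tert-butyl (4S)-4-methyl-1,2,3-oxathiazolidine-3-carboxylate 2-oxide (both sulfur epimers) | C[C@H]1COS(=O)N1C(=O)OC(C)(C)C | intermediate
15 | tert-butyl (4S)-4-methyl-1,2,3-oxathiazolidine-3-carboxylate 2,2-dioxide | C[C@H]1COS(=O)(=O)N1C(=O)OC(C)(C)C | intermediate
16 | 1-bromo-3,5-dimethoxybenzene | COc1cc(Br)cc(OC)c1 | starting material
17 | (3,5-dimethoxyphenyl)magnesium bromide | COc1cc([Mg]Br)cc(OC)c1 | intermediate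
18 | bromomagnesium N-(tert-butoxycarbonyl)-N-[(2S)-1-(3,5-dimethoxyphenyl)propan-2-yl]sulfamate | COc1cc(C[C@H](C)N(C(=O)OC(C)(C)C)S(=O)(=O)[O-])cc(OC)c1.[Mg+2].[Br-] | intermediate
19 | tert-butyl N-[(2S)-1-(3,5-dimethoxyphenyl)propan-2-yl]carbamate | COc1cc(C[C@H](C)NC(=O)OC(C)(C)C)cc(OC)c1 | intermediate
20 | tert-butyl N-[(2S)-1-(2-bromo-3,5-dimethoxyphenyl)propan-2-yl]carbamate | COc1cc(C[C@H](C)NC(=O)OC(C)(C)C)c(Br)c(OC)c1 | intermediate
21 | tert-butyl N-benzyl-N-[(2S)-1-(2-bromo-3,5-dimethoxyphenyl)propan-2-yl]carbamate | COc1cc(C[C@H](C)N(Cc2ccccc2)C(=O)OC(C)(C)C)c(Br)c(OC)c1 | intermediate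
22 | tert-butyl N-benzyl-N-[(2S)-1-[2-(4,5-dimethoxy-2-methylnaphthalen-1-yl)-3,5-dimethoxyphenyl]propan-2-yl]carbamate | COc1cc(C[C@H](C)N(Cc2ccccc2)C(=O)OC(C)(C)C)c(-c2c(C)cc(OC)c3c(OC)cccc23)c(OC)c1 | intermediate
23 | (2S)-N-benzyl-1-[2-(4,5-dimethoxy-2-methylnaphthalen-1-yl)-3,5-dimethoxyphenyl]propan-2-amine | COc1cc(C[C@H](C)NCc2ccccc2)c(-c2c(C)cc(OC)c3c(OC)cccc23)c(OC)c1 | intermediate
24 | acetaldehyde | CC=O | starting material
25 | N-benzyl-N-[(2S)-1-[2-(4,5-dimethoxy-2-methylnaphthalen-1-yl)-3,5-dimethoxyphenyl]propan-2-yl]ethaniminium trifluoroacetate | COc1cc(C[C@H](C)[N+](=CC)Cc2ccccc2)c(-c2c(C)cc(OC)c3c(OC)cccc23)c(OC)c1.[O-]C(=O)C(F)(F)F | intermediate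
26 | (1R,3S)-2-benzyl-5-(4,5-dimethoxy-2-methylnaphthalen-1-yl)-6,8-dimethoxy-1,3-dimethyl-1,2,3,4-tetrahydroisoquinoline (cis epimer) | COc1cc(OC)c2c(c1-c1c(C)cc(OC)c3c(OC)cccc13)C[C@H](C)N(Cc1ccccc1)[C@@H]2C | intermediate
27 | (1S,3S)-2-benzyl-5-(4,5-dimethoxy-2-methylnaphthalen-1-yl)-6,8-dimethoxy-1,3-dimethyl-1,2,3,4-tetrahydroisoquinoline | COc1cc(OC)c2c(c1-c1c(C)cc(OC)c3c(OC)cccc13)C[C@H](C)N(Cc1ccccc1)[C@H]2C | intermediate
28 | (1S,3S)-5-(4,5-dimethoxy-2-methylnaphthalen-1-yl)-6,8-dimethoxy-1,3-dimethyl-1,2,3,4-tetrahydroisoquinoline | COc1cc(OC)c2c(c1-c1c(C)cc(OC)c3c(OC)cccc13)C[C@H](C)N[C@H]2C | target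

**Count**
Total steps: 14. Longest linear sequence: 9 steps (steps 1–5 and 11–14; the amine branch, steps 6–14, is equally long).

**Steps most likely to fail**

1. Step 11. Transmetalation at the tetra-ortho-substituted junction is slow, so protodeboronation of the electron-rich boronic acid may outrun the coupling and return 8. The fallback sets out from 9 and keeps boron and water out of the coupling. Bromine–lithium exchange (n-BuLi, THF, −78 °C) to 10 and transmetalation with ZnCl2 should give (4,5-dimethoxy-2-methylnaphthalen-1-yl)zinc chloride F1. A Negishi coupling of F1 with 21 (Pd2(dba)3, RuPhos, THF, 70 °C), a reaction type established for tetra-ortho-substituted biaryls, would come back to the route at 22.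

2. Step 13. Equilibration at C1 may stall before the cis epimer is consumed, or the prolonged acid stage may let residual acetaldehyde alkylate the electron-rich naphthalene. The fallback sets out from 23 and reaches the target through an amide at a higher oxidation level. Hydrogenolysis (H2, 10% Pd/C, MeOH) would give the primary amine (2S)-1-[2-(4,5-dimethoxy-2-methylnaphthalen-1-yl)-3,5-dimethoxyphenyl]propan-2-amine F2. Acetylation (Ac2O, Et3N, CH2Cl2) would give N-[(2S)-1-[2-(4,5-dimethoxy-2-methylnaphthalen-1-yl)-3,5-dimethoxyphenyl]propan-2-yl]acetamide F3. Bischler–Napieralski cyclisation (POCl3, MeCN, reflux) at the same free ortho carbon would give (3S)-5-(4,5-dimethoxy-2-methylnaphthalen-1-yl)-6,8-dimethoxy-1,3-dimethyl-3,4-dihydroisoquinoline F4. Reduction of F4 with LiAlH4/AlMe3 in THF at −78 °C, a reagent pair established for trans-selective reduction of 1,3-dimethyl-3,4-dihydroisoquinolines, would come back to the route at 28.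

3. Step 4. Bromination may go partly into the other ring (C5 of 8, para to the C8 methoxy group) or twice. The fallback sets out from 7 and moves the halogenation to the naphthol stage, where the free hydroxyl group is the strongest donor and directs para within its own ring. NBS in MeCN at −20 °C should give 4-bromo-8-methoxy-3-methylnaphthalen-1-ol F5, and O-methylation of F5 (MeI, K2CO3, acetone, reflux) would come back to the route at 9.

**Further compounds**
F1 | step 11 | (4,5-dimethoxy-2-methylnaphthalen-1-yl)zinc chloride | Cl[Zn]c1c(C)cc(OC)c2c(OC)cccc12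
F2 | step 13 | (2S)-1-[2-(4,5-dimethoxy-2-methylnaphthalen-1-yl)-3,5-dimethoxyphenyl]propan-2-amine | COc1cc(C[C@H](C)N)c(-c2c(C)cc(OC)c3c(OC)cccc23)c(OC)c1
F3 | step 13 | N-[(2S)-1-[2-(4,5-dimethoxy-2-methylnaphthalen-1-yl)-3,5-dimethoxyphenyl]propan-2-yl]acetamide | COc1cc(C[C@H](C)NC(C)=O)c(-c2c(C)cc(OC)c3c(OC)cccc23)c(OC)c1
F4 | step 13 | (3S)-5-(4,5-dimethoxy-2-methylnaphthalen-1-yl)-6,8-dimethoxy-1,3-dimethyl-3,4-dihydroisoquinoline | COc1cc(OC)c2c(c1-c1c(C)cc(OC)c3c(OC)cccc13)C[C@H](C)N=C2C
F5 | step 4 | 4-bromo-8-methoxy-3-methylnaphthalen-1-ol | Cc1cc(O)c2c(OC)cccc2c1Br
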